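**Strategy.** The target is cut at the bond between the chain CH2 of the monocyclic unit and the alkene carbon that carries CH2OH. The acyclic E allylic alcohol C(CH2OH)=CH between the methylenecyclohexane ring and the decalin is the retron of a CuI-catalysed anti-carbomagnesiation of a 2-alkyn-1-ol. The propargylic alkoxide steers the Grignard carbon to the proximal alkyne carbon and a five-membered O–Mg–C chelate fixes the geometry. One operation therefore forges the C–C bond and the trisubstituted alkene with its free hydroxymethyl group. The precursor pair is a pent-2-yn-1-ol cut out of sclareol and a homo-γ-cyclogeranyl Grignard reagent.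

Key step: step 9

Remark on the chemistry: in step 7 the lipase is chosen to acylate the (R)-alcohol faster, so that the (S)-alcohol is the recovered component.

**Route**

Step 1
Reactants: 1 (−)-sclareol
Product: 2 4-[(1R,2R,4aS,8aS)-2-hydroxy-2,5,5,8a-tetramethyldecahydronaphthalen-1-yl]butan-2-one
Conditions: OsO4 (2 mol%), NaIO4 (4 equiv), 2,6-lutidine, dioxane–H2O, rt
Reagents that add atoms: none
Why: Lemieux–Johnson dihydroxylation–periodate cleavage of the vinyl carbinol; the intermediate triol is cleaved twice, so both vinyl carbons are excised and the carbinol carbon becomes the methyl ketone carbonyl, with the four decalin stereocentres untouched.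

Step 2
Reactants: 2 hydroxy ketone
Product: 3 4-[(1R,2R,4aS,8aS)-2,5,5,8a-tetramethyl-2-(trimethylsilyloxy)decahydronaphthalen-1-yl]butan-2-one
Conditions: N-(trimethylsilyl)imidazole, CH2Cl2, rt
Reagents that add atoms: N-(trimethylsilyl)imidazole, C[Si](C)(C)n1ccnc1
Why: Silyl ether formation with a neutral, powerful silyl donor should cap the hindered tertiary hydroxyl without enolising the ketone, which keeps the alkoxide out of the enolate chemistry of step 3.

Step 3
Reactants: 3 silyl ether ketone
Product: 6 5-[(1R,2R,4aS,8aS)-2,5,5,8a-tetramethyl-2-(trimethylsilyloxy)decahydronaphthalen-1-yl]pent-2-yn-1-ol, via enol phosphate 4 (not isolated), via lithium acetylide 5 (not isolated)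
Conditions: LiN(i-Pr)2 (1.1 equiv), THF, −78 °C; ClP(O)(OEt)2, −78 °C → rt; LiN(i-Pr)2 (2.3 equiv), −78 °C → rt; (CH2O)n, rt; sat. aq. NH4Cl
Reagents that add atoms: paraformaldehyde, as formaldehyde C=O
Why: Kinetic deprotonation at the methyl group and O-phosphorylation give the terminal enol phosphate, whose base-induced elimination (methyl ketone to terminal alkyne conversion) leaves the lithium acetylide, which adds to formaldehyde to give the propargylic alcohol.

Step 4
Reactants: 7 3-methylcyclohex-2-en-1-one; 8 ethyl bromoacetate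
Product: 10 ethyl 2-(2,2-dimethyl-6-oxocyclohexyl)acetate (racemic), via lithium enolate 9 (not isolated)
Conditions: Me2CuLi (from MeLi and CuI), Et2O, 0 °C; then 8, THF–HMPA, −40 °C → rt
Reagents that add atoms: lithium dimethylcuprate, [Li+].C[Cu-]C (made in the flask from methyllithium, [Li]C, and CuI)
Why: Conjugate addition of the Gilman cuprate builds the gem-dimethyl carbon and gives a regiodefined enolate, which the reactive α-bromo ester should C-alkylate at the carbon next to the new quaternary centre; the stereocentre is formed as a racemate.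

Step 5
Reactants: 10 keto ester
Product: 11 ethyl 2-(2,2-dimethyl-6-methylidenecyclohexyl)acetate (racemic)
Conditions: Ph3PCH3Br, KOtBu, THF, 0 °C → rt
Reagents that add atoms: methyltriphenylphosphonium bromide, C[P+](c1ccccc1)(c1ccccc1)c1ccccc1.[Br-]
Why: Wittig methylenation should take the ketone in preference to the ester and install the exocyclic methylene; the substrate is racemic, so α-epimerisation is of no consequence.

Step 6
Reactants: 11 methylene ester
Product: 12 2-(2,2-dimethyl-6-methylidenecyclohexyl)ethan-1-ol (racemic)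
Conditions: LiAlH4, Et2O, 0 °C
Reagents that add atoms: none
Why: Hydride reduction of the ester to the primary alcohol; the isolated 1,1-disubstituted alkene is inert to LiAlH4.

Step 7
Reactants: 12 racemic alcohol
Product: 13 2-[(1S)-2,2-dimethyl-6-methylidenecyclohexyl]ethan-1-ol
Conditions: lipase (panel hit that leaves 13 unreacted), vinyl acetate, t-BuOMe, rt, run past half conversion
Reagents that add atoms: none
Why: Lipase-catalysed kinetic resolution by irreversible transesterification; the enzyme should acylate one enantiomer of the primary alcohol faster, and the unreacted (S)-alcohol is recovered, which fixes the absolute configuration of the monocyclic stereocentre.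

Step 8
Reactants: 13 (S)-alcohol
Product: 14 (2S)-2-(2-bromoethyl)-1,1-dimethyl-3-methylidenecyclohexane
Conditions: CBr4, PPh3, CH2Cl2, 0 °C
Reagents that add atoms: carbon tetrabromide, BrC(Br)(Br)Br
Why: Appel bromination of the primary alcohol under neutral conditions; the stereocentre and the exocyclic alkene are not involved.

Step 9
Reactants: 6 alkynol; 14 (S)-bromide
Product: 19 (2E)-2-{2-[(1S)-2,2-dimethyl-6-methylidenecyclohexyl]ethyl}-5-[(1R,2R,4aS,8aS)-2-hydroxy-2,5,5,8a-tetramethyldecahydronaphthalen-1-yl]pent-2-en-1-ol (CNP0209309.1), via Grignard reagent 15 (not isolated), via bromomagnesium alkoxide 16 (not isolated), via oxamagnesacycle 17 (not isolated), via silyl ether 18 (not isolated)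
Conditions: 14, Mg, THF, rt (gives 15, 2 equiv); 6, EtMgBr (1.0 equiv), THF, 0 °C (gives 16); combine, CuI (10 mol%), THF, 50 °C; sat. aq. NH4Cl; then TBAF, THF, rt
Reagents that add atoms: none
Why: The alkylcopper–magnesium species formed from 15 and CuI is bound by the bromomagnesium alkoxide 16 and delivers the homo-γ-cyclogeranyl carbon to the alkyne carbon next to CH2O, while magnesium ends on the distal carbon on the opposite face, held by the alkoxide oxygen. The closest known reaction type is the copper-catalysed anti-carbomagnesiation of 2-alkyn-1-ols with Grignard reagents. No ring of the target is closed; the temporary five-membered C=C–Mg–O–CH2 chelate 17 closes by Mg–O coordination during the anti addition (formally 5-endo-dig at the alkyne) and is opened again on protonolysis. No stereocentre is created; the alkene geometry is the new stereo-element and follows from anti addition and stereoretentive protonolysis of the C–Mg bond, which places CH2OH trans to the decalin-bearing chain. The step needs regioselectivity (alkyl to the proximal carbon), secured by the alkoxide chelate, and chemoselectivity, secured because the exocyclic alkene and the TMS-masked tertiary hydroxyl are inert to the Grignard reagent. Fluoride then removes the silyl group from 18 in the same flask.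

**Compound list**

1 | (−)-sclareol, (13R)-labd-14-ene-8α,13-diol | C=C[C@](C)(O)CC[C@@H]1[C@@]2(C)CCCC(C)(C)[C@@H]2CC[C@@]1(C)O | starting material
2 | 4-[(1R,2R,4aS,8aS)-2-hydroxy-2,5,5,8a-tetramethyldecahydronaphthalen-1-yl]butan-2-one | CC(=O)CC[C@@H]1[C@@]2(C)CCCC(C)(C)[C@@H]2CC[C@@]1(C)O | intermediate
3 | 4-[(1R,2R,4aS,8aS)-2,5,5,8a-tetramethyl-2-(trimethylsilyloxy)decahydronaphthalen-1-yl]butan-2-one | CC(=O)CC[C@@H]1[C@@]2(C)CCCC(C)(C)[C@@H]2CC[C@@]1(C)O[Si](C)(C)C | intermediate
4 | enol phosphate, diethyl 4-[(1R,2R,4aS,8aS)-2,5,5,8a-tetramethyl-2-(trimethylsilyloxy)decahydronaphthalen-1-yl]but-1-en-2-yl phosphate, formed in the flask | C=C(OP(=O)(OCC)OCC)CC[C@@H]1[C@@]2(C)CCCC(C)(C)[C@@H]2CC[C@@]1(C)O[Si](C)(C)C | intermediate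
5 | lithium acetylide, {4-[(1R,2R,4aS,8aS)-2,5,5,8a-tetramethyl-2-(trimethylsilyloxy)decahydronaphthalen-1-yl]but-1-yn-1-yl}lithium, formed in the flask | [Li]C#CCC[C@@H]1[C@@]2(C)CCCC(C)(C)[C@@H]2CC[C@@]1(C)O[Si](C)(C)C | intermediate
6 | 5-[(1R,2R,4aS,8aS)-2,5,5,8a-tetramethyl-2-(trimethylsilyloxy)decahydronaphthalen-1-yl]pent-2-yn-1-ol | OCC#CCC[C@@H]1[C@@]2(C)CCCC(C)(C)[C@@H]2CC[C@@]1(C)O[Si](C)(C)C | intermediate
7 | 3-methylcyclohex-2-en-1-one | CC1=CC(=O)CCC1 | starting material
8 | ethyl bromoacetate | CCOC(=O)CBr | starting material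
9 | lithium 3,3-dimethylcyclohex-1-en-1-olate, formed in the flask | [Li]OC1=CC(C)(C)CCC1 | intermediate
10 | ethyl 2-(2,2-dimethyl-6-oxocyclohexyl)acetate, racemic | CCOC(=O)CC1C(=O)CCCC1(C)C | intermediate
11 | ethyl 2-(2,2-dimethyl-6-methylidenecyclohexyl)acetate, racemic | CCOC(=O)CC1C(=C)CCCC1(C)C | intermediate
12 | 2-(2,2-dimethyl-6-methylidenecyclohexyl)ethan-1-ol, racemic | OCCC1C(=C)CCCC1(C)C | intermediate
13 | 2-[(1S)-2,2-dimethyl-6-methylidenecyclohexyl]ethan-1-ol | C=C1CCCC(C)(C)[C@@H]1CCO | intermediate
14 | (2S)-2-(2-bromoethyl)-1,1-dimethyl-3-methylidenecyclohexane | C=C1CCCC(C)(C)[C@@H]1CCBr | intermediate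
15 | {2-[(1S)-2,2-dimethyl-6-methylidenecyclohexyl]ethyl}magnesium bromide, formed in the flask | C=C1CCCC(C)(C)[C@@H]1CC[Mg]Br | intermediate
16 | bromomagnesium alkoxide of 6, formed in the flask | Br[Mg]OCC#CCC[C@@H]1[C@@]2(C)CCCC(C)(C)[C@@H]2CC[C@@]1(C)O[Si](C)(C)C | intermediate
17 | oxamagnesacycle (2,5-dihydro-1,2-oxamagnesole carrying the decalinylethyl chain on the magnesium-bound carbon and the cyclohexylethyl chain on the neighbouring ring carbon), formed in the flask | C=C1CCCC(C)(C)[C@@H]1CCC2=C(CC[C@@H]3[C@@]4(C)CCCC(C)(C)[C@@H]4CC[C@@]3(C)O[Si](C)(C)C)[Mg]OC2 | intermediate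
18 | trimethylsilyl ether of the target at the tertiary hydroxyl, (2E)-configured, formed in the flask | C=C1CCCC(C)(C)[C@@H]1CC/C(=C\CC[C@@H]1[C@@]2(C)CCCC(C)(C)[C@@H]2CC[C@@]1(C)O[Si](C)(C)C)CO | intermediate
19 | (2E)-2-{2-[(1S)-2,2-dimethyl-6-methylidenecyclohexyl]ethyl}-5-[(1R,2R,4aS,8aS)-2-hydroxy-2,5,5,8a-tetramethyldecahydronaphthalen-1-yl]pent-2-en-1-ol (CNP0209309.1) | C=C1CCCC(C)(C)[C@@H]1CC/C(=C\CC[C@@H]1[C@@]2(C)CCCC(C)(C)[C@@H]2CC[C@@]1(C)O)CO | target

**Step count.** Total: 9 steps. Longest linear sequence: 6 steps (7 → 10 → 11 → 12 → 13 → 14 → 19, steps 4 to 9). The sclareol branch contributes 3 steps before the coupling.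

**Steps most likely to fail, with fallbacks**

1. Step 9. The carbometalation of an internal alkynol by a β-branched primary alkyl Grignard reagent may be slow. Reduction of the alkyne by β-hydride transfer from the alkylcopper species, or loss of regiocontrol, could then compete.
Fallback, from 6 and 15, returning at 18: [Cp*RuCl]4-catalysed trans-hydrostannation of 6 with Bu3SnH (CH2Cl2, rt) should place tin on the alkyne carbon next to CH2OH and hydrogen anti to it, giving the (Z)-alkenylstannane F1. Iododestannylation (I2, CH2Cl2, 0 °C) gives the (Z)-2-iodo allylic alcohol F2 with retention. The Grignard reagent 15 is treated with 9-methoxy-9-borabicyclo[3.3.1]nonane (THF, −78 °C → rt) to give the bromomagnesium alkyl(methoxy)borate F3. A B-alkyl Suzuki–Miyaura coupling of F2 with F3 (PdCl2(dppf), DMF–THF, 50 °C) then forms the same C–C bond with retention of the alkene geometry and gives 18, which fluoride converts to 19 as in step 9.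

2. Step 7. Enantiodiscrimination by the lipase may be weak, because the stereocentre lies two carbons from the reacting oxygen, which would leave the recovered alcohol with insufficient enantiomeric purity.
Fallback, from 11, returning at 13: saponification (LiOH, THF–H2O) gives the racemic 2-(2,2-dimethyl-6-methylidenecyclohexyl)acetic acid F4. Classical resolution with the 1-phenylethylamine enantiomer that forms the less soluble salt with the (S)-acid (fractional crystallisation from acetone) gives the diastereomerically pure ammonium salt F5. Acidification liberates 2-[(1S)-2,2-dimethyl-6-methylidenecyclohexyl]acetic acid F6, and LiAlH4 reduction gives 13.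

3. Step 4. C-alkylation of the enolate next to the new quaternary carbon may be slow, so that proton transfer between product and enolate, polyalkylation and O-alkylation compete.
Fallback, from 7, returning at 11: the cuprate-derived enolate 9 is trapped with PhNTf2 to give 3,3-dimethylcyclohex-1-en-1-yl trifluoromethanesulfonate F7. Carbonylation (Pd(OAc)2, PPh3, CO, MeOH, Et3N, DMF, 60 °C) gives methyl 3,3-dimethylcyclohex-1-ene-1-carboxylate F8, and i-Bu2AlH (CH2Cl2, −78 °C) gives (3,3-dimethylcyclohex-1-en-1-yl)methanol F9. A Johnson–Claisen rearrangement (MeC(OEt)3, cat. EtCO2H, 140 °C) then delivers the acetate unit to the ring carbon next to the gem-dimethyl group and moves the double bond into the exocyclic position, giving 11 directly.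

**Further compounds**

F1 | step 9 | (2Z)-5-[(1R,2R,4aS,8aS)-2,5,5,8a-tetramethyl-2-(trimethylsilyloxy)decahydronaphthalen-1-yl]-2-(tributylstannyl)pent-2-en-1-ol | CCCC[Sn](CCCC)(CCCC)/C(CO)=C\CC[C@@H]1[C@@]2(C)CCCC(C)(C)[C@@H]2CC[C@@]1(C)O[Si](C)(C)C
F2 | step 9 | (2Z)-2-iodo-5-[(1R,2R,4aS,8aS)-2,5,5,8a-tetramethyl-2-(trimethylsilyloxy)decahydronaphthalen-1-yl]pent-2-en-1-ol | I/C(CO)=C\CC[C@@H]1[C@@]2(C)CCCC(C)(C)[C@@H]2CC[C@@]1(C)O[Si](C)(C)C
F3 | step 9 | bromomagnesium {2-[(1S)-2,2-dimethyl-6-methylidenecyclohexyl]ethyl}(methoxy)-9-borabicyclo[3.3.1]nonan-9-uide | C=C1CCCC(C)(C)[C@@H]1CC[B-]2(OC)C3CCCC2CCC3.[Mg+]Br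
F4 | step 7 | 2-(2,2-dimethyl-6-methylidenecyclohexyl)acetic acid, racemic | OC(=O)CC1C(=C)CCCC1(C)C
F5 | step 7 | 1-phenylethylammonium 2-[(1S)-2,2-dimethyl-6-methylidenecyclohexyl]acetate (single diastereomer; the SMILES omits the configuration of the amine) | C=C1CCCC(C)(C)[C@@H]1CC(=O)[O-].CC([NH3+])c1ccccc1
F6 | step 7 | 2-[(1S)-2,2-dimethyl-6-methylidenecyclohexyl]acetic acid | C=C1CCCC(C)(C)[C@@H]1CC(=O)O
F7 | step 4 | 3,3-dimethylcyclohex-1-en-1-yl trifluoromethanesulfonate | O=S(=O)(OC1=CC(C)(C)CCC1)C(F)(F)F
F8 | step 4 | methyl 3,3-dimethylcyclohex-1-ene-1-carboxylate | COC(=O)C1=CC(C)(C)CCC1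
F9 | step 4 | (3,3-dimethylcyclohex-1-en-1-yl)methanol | OCC1=CC(C)(C)CCC1
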